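## Analysis of the target

The target is an ent-labdane: a trans-fused decalin (ring A: C1–C5 and C10; ring B: C5–C10) that carries on C9 a two-carbon chain (C11–C12) ending at the α-carbon C13 of a but-2-en-4-olide (C13–C16). Six contiguous stereocentres sit on the bicycle: C3 (equatorial hydroxyl), the quaternary C4 (equatorial C18 methyl, axial C19 hydroxymethyl), C5 (axial hydrogen), C8 (equatorial C17 hydroxymethyl), C9 (equatorial side chain) and the quaternary C10 (axial C20 methyl). C19 and C20 are syn and 1,3-diaxial across C5, C11 lies on the face of C20, H5 and H9 lie on the other face, and the groups on C8 and C9 are trans-diequatorial, so the C8 configuration is the thermodynamic one. The sensitive parts are the butenolide, which does not survive hydride reagents, strong base or catalytic hydrogenation, and the four oxygenated carbons C3, C11 (as chain precursor), C17 and C19, which have to be told apart. The synthesis is hard because of the two quaternary centres C4 and C10 with their syn relationship, the two different one-carbon groups on C4, and the need to set C9 and C10 together. The strategy rests on ring B: C8 bears a one-carbon group that can begin as the ester of a 2-pyrone-3-carboxylate (pyrone C3 = C8, pyrone C6 = C5), and the cis pair C20/C11 on C10/C9 is the image of an E-trisubstituted alkene. Ring B is therefore a diene plus a dienophile, and ring A is the tether between them.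

## Retrosynthetic reasoning

Atoms are numbered as in the labdane skeleton; compounds carry the numbers used in the steps.

**30 ⇒ 29.** The hydroxyl groups at C3, C17 and C19 are unmasked last by one global desilylation. Silyl ethers are the only protecting groups at that stage because the butenolide tolerates their acidic removal but not basic or reductive deprotection.

**29 ⇒ 26 + 27.** The C12–C13 bond is cut between the chain and the lactone. This keeps the butenolide out of every reduction and brings it in as the commercial bromolactone 27. Forward, the vinyl group of 26 is hydroborated at C12 and the primary borane 28 is coupled with 27.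

**26 ⇒ 25 ⇒ 24 ⇒ 23 ⇒ 22.** The C11=C12 bond is cut to aldehyde 25, and this to alcohol 24. C11 must be freed alone among three primary carbinols. In 23 it is the only primary tert-butyldimethylsilyl ether, next to two tert-butyldiphenylsilyl ethers (C17, C19) and a hindered secondary silyl ether (C3), so mild acid distinguishes it. The diphenylsilyl groups go onto diol 22.

**22 ⇒ 21 ⇒ 20 ⇒ 19.** Both hydroxymethyl groups are traced to methyl esters, reduced together. The four C–H bonds at C5–C8 are traced to the diene of 19: hydrogenation from the face opposite C20 fixes C5 (trans fusion), and the C8 ester is then equilibrated to the equatorial position, so C8 asks nothing of the ring-forming step.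

**19 ⇒ 18 ⇒ 17 (key disconnection).** C5–C10 and C8–C9 are cut, which opens both rings at once and leads to the acyclic pyrone triene 17 through the bridged lactone 18. These bonds are chosen because the cycloaddition delivers C9 and C10 together from the alkene geometry, while the decarboxylative cycloreversion flattens C5 and C8 so that no ring-fusion selectivity is demanded. Forward, the reaction has to choose one alkene face relative to C3 and C4.

**17 ⇒ 16 ⇒ 14 + 15.** The pyrone is cut at the C6–C7 bond and at the lactone C–O bond, giving methyl ketone 14 and the malonate 15. Ketone 14 has a quaternary α-carbon on one side, so only its methyl group can enolise and the annulation is regiochemically unambiguous.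

**14 ⇒ 13 ⇒ 12.** The C5 carbonyl is traced to a vinyl group (Markovnikov oxidation) after silylation of the C3 hydroxyl. A vinyl group is the only acetyl equivalent that can sit on C4 through the enolate step before it.

**12 ⇒ 11 ⇒ 10.** The C4–C18 bond is cut. A chelated dianion is methylated anti to the carbinol oxygen, and the required C4 configuration has the methyl group in exactly that position. Methyl must therefore be the last group to arrive, and the two-carbon unit must already be on C4. A plain 3-hydroxy ester alkylated twice would need that unit as the first electrophile, which neither a vinyl nor an acetyl group can be, and an aldehyde as first electrophile would leave a diol that cannot be differentiated.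

**10 ⇒ 9 ⇒ 8 ⇒ 7 + 4.** The C3–C4 bond is cut by an auxiliary-controlled aldol between crotonyl imide 7 (through dienolate 8) and aldehyde 4. It sets C3 absolutely and brings C4, C19 and the vinyl unit in one step. The C4 configuration of 9 is irrelevant because step 7 re-forms it.

**4 ⇒ 3 ⇒ 2 ⇒ 1 and 7 ⇒ 5 + 6.** Aldehyde 4 already holds C1, C2, C3, C9, C10, C11 and C20 with the E alkene. It comes from geraniol 1 by silylation, epoxidation of the distal alkene and glycol-type cleavage, which uses the natural E geometry instead of building it. Imide 7 is the N-acyl derivative of auxiliary 5 and acid chloride 6.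

## Alternatives that were turned down

**Alternative 1:** Vicinal difunctionalisation of a ring B enone.
- Disconnection: C9–C11 and C10–C1, on the ring B enone A1, (S)-2-methyl-4-(silyloxymethyl)cyclohex-2-enone.
- Forward key step: copper-catalysed conjugate addition of vinylmagnesium bromide A2 to C9 of A1, then alkylation of the C10 enolate with (E)-1,3-dichlorobut-2-ene A3, gives ketone A4 in one flask. No ring closes.
- For: the vinyl group should add anti to the C8 substituent and the alkylating agent anti to the new vinyl group, so C8, C9 and C10 come out correctly by relay from one stereocentre. The C11=C12 vinyl group is present at once, whereas the chosen route reaches it only at 26 after three extra operations. On both points this alternative is stronger.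
- Against: ring A is still open. Hydrolysis of the vinyl chloride and aldol closure would give a C4=C5 enone with a C3 ketone, after which C18 and C19 on C4, H5 and the C3 carbinol must all be set on the bicycle, including the awkward choice of which C4 group becomes axial. A1 must itself be made as one enantiomer. Alkylation of a tetrasubstituted enolate at C10 competes with proton transfer and alkylation at C6.
- Comparison: the chosen strategy pays for its longer way to the vinyl group by closing both rings and setting C9 and C10 in one step, with C3 and C4 already fixed in acyclic 17.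

**Alternative 2:** Amine-catalysed desymmetrising aldol.
- Disconnection: C4=C5 of the enedione ester A6, back to the prochiral triketone A5 (a 2-methylcyclohexane-1,3-dione carrying a 3-oxopentanoate chain on C10).
- Forward key step: a chiral amine catalyst makes the side-chain C4 nucleophilic and condenses it with one of the two enantiotopic ring ketones (C5); dehydration closes ring A and sets C10.
- For: catalytic asymmetric, cheap achiral materials, a reaction class of high reliability and scalability, and C19 already an ester on C4. In origin of chirality (catalytic, against the stoichiometric auxiliary 5) and in confidence in the key step it is stronger than the chosen strategy.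
- Against: only C10 is set. C3, C4, C5, C8 and C9 and three carbon–carbon bonds (C18, C11, C17) remain, on a trione whose C3 and C9 ketones must be differentiated. The C9 ketone has to become a CH bearing the chain next to a new C8 hydroxymethyl, which costs several homologations and two stereocentres.
- Comparison: a safer first step but a much longer sequence after it. The chosen cycloaddition delivers ring B with its C8, C9 and C10 substituents in the ring-forming step.

**Alternative 3:** Epoxy silyl ether ring contraction.
- Disconnection: C3–C4 of aldehyde A9, back to the seven-membered-ring epoxy silyl ether A7 in which C19 is a ring atom between C3 and C4.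
- Forward key step: the bulky Lewis acid A8, methylaluminium bis(4-bromo-2,6-di-tert-butylphenoxide), opens the C4–C19 epoxide at tertiary C4. The silyloxy-bearing C3 migrates from C19 to C4 anti to the leaving oxygen, contracting the ring to ring A and releasing C19 as the aldehyde.
- For: the migration is stereospecific, so quaternary C4 is formed with axial C19 at a useful oxidation level and with the C3 oxygen in place. On control of C4 it is stronger than the chosen strategy, which relies on a chelate-controlled enolate methylation.
- Against: A7 already contains ring B with C5, C8, C9 and C10 set, plus a seven-membered ring and a trisubstituted epoxide of defined configuration. All skeletal work lies before the key step, which adds one bond, one stereocentre and no ring. Migration of C5 or of hydride can compete.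
- Comparison: it solves one centre late and precisely; the chosen strategy solves both rings and two centres early, from a ten-step acyclic precursor.

Key step: step 11

Assumption: compounds 1, 5, 6, 15 and 27 are taken as commercial; labdane atom numbers (C1–C20) are used for all intermediates, including acyclic ones.

## Steps

Step 1
Reactants: 1 geraniol
Product: 2 geranyl tert-butyldimethylsilyl ether
Conditions: TBSCl, imidazole, DMF, 0 → 25 °C
Reagents that add atoms: tert-butyldimethylsilyl chloride, CC(C)(C)[Si](C)(C)Cl
Why: Standard silylation of a primary allylic alcohol; the ether becomes the C11 oxygen and stays until step 16.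

Step 2
Reactants: 2 geranyl tert-butyldimethylsilyl ether
Product: 3 6,7-epoxide of 2 (racemic at the epoxide carbon)
Conditions: mCPBA, NaHCO3, CH2Cl2, −20 → 0 °C
Reagents that add atoms: 3-chloroperoxybenzoic acid, O=C(OO)c1cccc(Cl)c1
Why: Prilezhaev epoxidation is expected at the distal trisubstituted alkene, which is more electron-rich and less hindered than the alkene next to the silyloxy group. The epoxide stereocentre is destroyed in step 3.

Step 3
Reactants: 3 6,7-epoxide of 2
Product: 4 (4E)-6-(tert-butyldimethylsilyloxy)-4-methylhex-4-enal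
Conditions: H5IO6, THF/Et2O, 0 °C
Reagents that add atoms: none
Why: Periodic acid opens the epoxide to the glycol and cleaves it (Malaprade-type cleavage), releasing acetone and the aldehyde that holds C3, C2, C1, C10(C20)=C9 and C11 with the E geometry of geraniol.

Step 4
Reactants: 5 (4S)-4-benzyloxazolidin-2-one; 6 (2E)-but-2-enoyl chloride
Product: 7 (4S)-4-benzyl-3-[(2E)-but-2-enoyl]oxazolidin-2-one
Conditions: nBuLi, THF, −78 °C; then 6, −78 → 0 °C
Reagents that add atoms: none
Why: N-Acylation of the lithiated oxazolidinone, the usual way to such imides.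

Step 5
Reactants: 7 (4S)-4-benzyl-3-[(2E)-but-2-enoyl]oxazolidin-2-one; 4 (4E)-6-(tert-butyldimethylsilyloxy)-4-methylhex-4-enal
Product: 9 (4S)-4-benzyl-3-[(2S,3R,6E)-8-(tert-butyldimethylsilyloxy)-2-ethenyl-3-hydroxy-6-methyloct-6-enoyl]oxazolidin-2-one, via dibutylboron dienolate 8 (not isolated)
Conditions: Bu2BOTf, Et3N, CH2Cl2, −78 → 0 °C; then 4, −78 → 0 °C; pH 7 buffer, MeOH, H2O2, 0 °C
Reagents that add atoms: none
Why: Evans syn aldol: γ-deprotonation gives the Z boron dienolate 8, which reacts at its α-carbon through a Zimmerman–Traxler chair on the face away from the benzyl group, setting C3 as R and placing C4, C19 and the vinyl group (future C5–C6). The C4 configuration is provisional.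

Step 6
Reactants: 9 aldol imide
Product: 10 methyl (2S,3R,6E)-8-(tert-butyldimethylsilyloxy)-2-ethenyl-3-hydroxy-6-methyloct-6-enoate
Conditions: MeOMgBr (from MeMgBr and MeOH), MeOH/CH2Cl2, 0 °C
Reagents that add atoms: methanol, CO
Why: Magnesium-chelate-assisted methanolysis of the imide carbonyl is mild enough to avoid retro-aldol and returns auxiliary 5. Any shift of the alkene into conjugation is harmless, because step 7 makes the same dienolate from either isomer.

Step 7
Reactants: 10 hydroxy ester
Product: 12 methyl (2S,3R,6E)-8-(tert-butyldimethylsilyloxy)-2-ethenyl-3-hydroxy-2,6-dimethyloct-6-enoate, via dilithium alkoxide dienolate 11 (not isolated)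
Conditions: LiN(iPr)2 (2.3 equiv), THF, −78 → −20 °C; then MeI, DMPU, −78 → −10 °C; aq. NH4Cl
Reagents that add atoms: iodomethane, CI
Why: Fráter–Seebach alkylation: the lithium alkoxide and the enolate oxygen form a six-membered chelate, and iodomethane attacks the α-carbon (the usual site for ester dienolates) on the face away from the C2 chain. C18 therefore ends anti to the C3 oxygen and the vinyl group stays syn, which is the C4 configuration of the target.

Step 8
Reactants: 12 quaternary hydroxy ester
Product: 13 methyl (2S,3R,6E)-3,8-bis(tert-butyldimethylsilyloxy)-2-ethenyl-2,6-dimethyloct-6-enoate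
Conditions: TBSOTf, 2,6-lutidine, CH2Cl2, −78 → 0 °C
Reagents that add atoms: tert-butyldimethylsilyl trifluoromethanesulfonate, CC(C)(C)[Si](C)(C)OS(=O)(=O)C(F)(F)F
Why: The silyl triflate silylates the hindered secondary hydroxyl next to the quaternary carbon; the bulky ether is the conformational anchor of step 11.

Step 9
Reactants: 13 bis-silyl vinyl ester
Product: 14 methyl (2R,3R,6E)-2-acetyl-3,8-bis(tert-butyldimethylsilyloxy)-2,6-dimethyloct-6-enoate
Conditions: PdCl2(Quinox) (5 mol %; Quinox = 2-(4,5-dihydrooxazol-2-yl)quinoline), AgSbF6 (12 mol %), aq. tBuOOH, CH2Cl2, 0 → 25 °C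
Reagents that add atoms: tert-butyl hydroperoxide, CC(C)(C)OO
Why: Wacker-type oxidation by divalent palladium converts only the monosubstituted alkene into the methyl ketone (Markovnikov); the trisubstituted alkene does not bind the catalyst competitively. The quinoline–oxazoline ligand is chosen because it keeps Markovnikov selectivity when coordinating oxygen functions are nearby.

Step 10
Reactants: 14 methyl ketone; 15 dimethyl methoxymethylenemalonate
Product: 17 pyrone triene methyl 6-[(2R,3R,6E)-3,8-bis(tert-butyldimethylsilyloxy)-1-methoxy-2,6-dimethyl-1-oxooct-6-en-2-yl]-2-oxo-2H-pyran-3-carboxylate, via keto alkylidenemalonate 16 (not isolated)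
Conditions: LiN(SiMe3)2, THF, −78 °C; then 15, −78 → 25 °C; aq. NH4Cl; then PPTS (cat.), PhMe, 60 °C
Reagents that add atoms: none
Why: Known pyrone annulation: the only possible enolate of 14 (methyl side; the other α-carbon is quaternary) adds to 15 with loss of methoxide to give 16, whose enol oxygen lactonises onto the cis ester to give the 6-substituted 2-pyrone-3-carboxylate. C6, C7, C8 and C17 are now in place.

Step 11
Reactants: 17 pyrone triene
Product: 19 bicyclic dienoate (C5=C6–C7=C8; C17 and C19 methyl esters; C9 and C10 set), via bridged lactone cycloadduct 18 (not isolated)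
Conditions: 1,2-dichlorobenzene (0.01 M), BHT, 180 °C, sealed vessel, Ar
Reagents that add atoms: none
Why: On heating, the electron-poor pyrone of 17 acts as the diene (C5=C6–C7=C8) towards the tethered alkene C9=C10 in a concerted, suprafacial [4+2] addition that forms C5–C10 and C8–C9 and gives the bridged lactone 18, which then loses CO2 by retro-[4+2] to leave the dienoate 19. The closest known reaction type is the intramolecular Diels–Alder reaction of 2-pyrone-3-carboxylates with tethered alkenes followed by thermal decarboxylation. Ring B closes as the six-membered cycloadduct ring, and ring A closes through the C5–C10 bond as the six-membered ring defined by the four-atom tether C4–C3–C2–C1, which also fixes the regiochemistry. C9 is controlled by the E geometry of the alkene, since suprafacial addition keeps C20 and C11 cis. C10 is controlled by the tether conformation: in the chair-like arrangement C9 must lie anti to C4 about the forming C5–C10 bond, so C20 is axial on ring A and ends syn to whichever C4 substituent is axial, and with the C3 silyloxy group equatorial and the flat, smaller ester (not the methyl group) axial, that substituent is C19. The other chair would put the silyloxy group axial against a pyrone ring atom and the C18 methyl against C20, so both elements push the same way. The only selectivity the step needs is this choice of alkene face relative to C3 and C4, because the orientation of the lactone bridge and the configurations at C5 and C8 are erased when CO2 leaves. High dilution and a radical inhibitor limit intermolecular reactions, and the temperature is kept at the minimum needed for CO2 loss to avoid 1,5-hydrogen shifts in 19.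

Step 12
Reactants: 19 bicyclic dienoate
Product: 20 saturated trans-decalin diester with the C8 ester axial (8-epimer of 21)
Conditions: H2 (4 atm), PtO2, EtOAc, 25 °C
Reagents that add atoms: none
Why: Heterogeneous hydrogenation should deliver hydrogen to the diene face opposite the C20 methyl and the axial C19 ester, which sets H5 anti to C20 (trans fusion) and provisionally places the C8 ester axial. Any equatorial C8 epimer formed alongside converges in step 13.

Step 13
Reactants: 20 saturated diester (C8 ester axial)
Product: 21 saturated trans-decalin diester with the C8 ester equatorial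
Conditions: NaOMe, MeOH, 60 °C
Reagents that add atoms: none
Why: Thermodynamic epimerisation through the C8 ester enolate relieves the 1,3-diaxial ester/C20 interaction and gives the trans-diequatorial C8/C9 pair. C8 is the only enolisable stereocentre, since the C19 ester sits on quaternary C4.

Step 14
Reactants: 21 saturated diester (C8 ester equatorial)
Product: 22 C17,C19-diol with C3 and C11 tert-butyldimethylsilyl ethers
Conditions: LiAlH4, THF, 0 → 50 °C
Reagents that add atoms: none
Why: Hydride reduction of both esters, including the hindered neopentyl C19 ester; silyl ethers are stable to the reagent.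

Step 15
Reactants: 22 C17,C19-diol
Product: 23 C17,C19-bis(tert-butyldiphenylsilyl) ether with C3 and C11 tert-butyldimethylsilyl ethers
Conditions: TBDPSCl, imidazole, DMAP (cat.), DMF, 40 °C
Reagents that add atoms: tert-butyldiphenylsilyl chloride, CC(C)(C)[Si](Cl)(c1ccccc1)c1ccccc1
Why: Silylation of the two primary hydroxyls with a group about a hundred times more acid-stable than the primary tert-butyldimethylsilyl ether, which makes C11 addressable alone.

Step 16
Reactants: 23 tetrasilyl ether
Product: 24 C11 primary alcohol (C3 tert-butyldimethylsilyl ether; C17 and C19 tert-butyldiphenylsilyl ethers)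
Conditions: CSA (0.1 equiv), MeOH/CH2Cl2, 0 °C
Reagents that add atoms: none
Why: Acid-catalysed methanolysis removes the primary tert-butyldimethylsilyl ether selectively; the diphenylsilyl ethers and the hindered secondary C3 ether beside quaternary C4 react far more slowly.

Step 17
Reactants: 24 C11 alcohol
Product: 25 C11 aldehyde
Conditions: Dess–Martin periodinane, NaHCO3, CH2Cl2, 0 → 25 °C
Reagents that add atoms: none
Why: Neutral, buffered oxidation of a primary alcohol; the equatorial aldehyde on C9 is the more stable epimer, so C9 is not endangered.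

Step 18
Reactants: 25 C11 aldehyde
Product: 26 C9-vinyl compound (C11=C12)
Conditions: Ph3PCH3Br, KN(SiMe3)2, THF, 0 °C; then 25, 0 → 25 °C
Reagents that add atoms: methyltriphenylphosphonium bromide, C[P+](c1ccccc1)(c1ccccc1)c1ccccc1.[Br-]
Why: Wittig methylenation adds C12; the unstabilised ylide reacts readily with hindered aldehydes and leaves silyl ethers untouched.

Step 19
Reactants: 26 C9-vinyl compound; 27 3-bromofuran-2(5H)-one
Product: 29 silyl-protected target (C3 tert-butyldimethylsilyl; C17 and C19 tert-butyldiphenylsilyl), via B-alkyl-9-BBN borane 28 (not isolated)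
Conditions: 9-BBN dimer, THF, 25 → 50 °C; then aq. K3PO4, PdCl2(dppf), AsPh3, 27, DMF, 25 °C
Reagents that add atoms: none
Why: Anti-Markovnikov hydroboration of the only alkene puts boron on C12, and B-alkyl Suzuki–Miyaura coupling of 28 with the α-bromobutenolide 27 on zerovalent palladium forms C12–C13. The mild phosphate base and room temperature spare the lactone.

Step 20
Reactants: 29 silyl-protected target
Product: 30 14-deoxy-17-hydroxyandrographolide
Conditions: HF·pyridine, pyridine, THF, 0 → 40 °C
Reagents that add atoms: none
Why: Buffered fluoride removes all three silyl ethers in one operation under conditions to which the butenolide and the 1,3-diol are inert.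

## Compound list

1 | geraniol, (2E)-3,7-dimethylocta-2,6-dien-1-ol | CC(C)=CCC/C(C)=C/CO | starting material
2 | geranyl tert-butyldimethylsilyl ether | CC(C)=CCC/C(C)=C/CO[Si](C)(C)C(C)(C)C | intermediate
3 | 6,7-epoxide of 2, racemic at the epoxide carbon | CC1(C)OC1CC/C(C)=C/CO[Si](C)(C)C(C)(C)C | intermediate
4 | (4E)-6-(tert-butyldimethylsilyloxy)-4-methylhex-4-enal | O=CCC/C(C)=C/CO[Si](C)(C)C(C)(C)C | intermediate
5 | (4S)-4-benzyloxazolidin-2-one | O=C1N[C@@H](Cc2ccccc2)CO1 | starting material
6 | (2E)-but-2-enoyl chloride | C/C=C/C(=O)Cl | starting material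
7 | (4S)-4-benzyl-3-[(2E)-but-2-enoyl]oxazolidin-2-one | C/C=C/C(=O)N1[C@@H](Cc2ccccc2)COC1=O | intermediate
8 | dibutylboron (Z)-dienolate of 7 | C=C/C=C(\OB(CCCC)CCCC)N1[C@@H](Cc2ccccc2)COC1=O | intermediate
9 | (4S)-4-benzyl-3-[(2S,3R,6E)-8-(tert-butyldimethylsilyloxy)-2-ethenyl-3-hydroxy-6-methyloct-6-enoyl]oxazolidin-2-one | O=C1OC[C@H](Cc2ccccc2)N1C(=O)[C@@H](C=C)[C@H](O)CC/C(C)=C/CO[Si](C)(C)C(C)(C)C | intermediate
10 | methyl (2S,3R,6E)-8-(tert-butyldimethylsilyloxy)-2-ethenyl-3-hydroxy-6-methyloct-6-enoate | C=C[C@H](C(=O)OC)[C@H](O)CC/C(C)=C/CO[Si](C)(C)C(C)(C)C | intermediate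
11 | dilithium alkoxide dienolate of 10 (enolate oxygen cis to C3, chelated) | C=C/C(=C(/[O-])OC)[C@H]([O-])CC/C(C)=C/CO[Si](C)(C)C(C)(C)C.[Li+].[Li+] | intermediate
12 | methyl (2S,3R,6E)-8-(tert-butyldimethylsilyloxy)-2-ethenyl-3-hydroxy-2,6-dimethyloct-6-enoate | C=C[C@](C)(C(=O)OC)[C@H](O)CC/C(C)=C/CO[Si](C)(C)C(C)(C)C | intermediate
13 | methyl (2S,3R,6E)-3,8-bis(tert-butyldimethylsilyloxy)-2-ethenyl-2,6-dimethyloct-6-enoate | C=C[C@](C)(C(=O)OC)[C@H](O[Si](C)(C)C(C)(C)C)CC/C(C)=C/CO[Si](C)(C)C(C)(C)C | intermediate
14 | methyl (2R,3R,6E)-2-acetyl-3,8-bis(tert-butyldimethylsilyloxy)-2,6-dimethyloct-6-enoate | CC(=O)[C@](C)(C(=O)OC)[C@H](O[Si](C)(C)C(C)(C)C)CC/C(C)=C/CO[Si](C)(C)C(C)(C)C | intermediate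
15 | dimethyl 2-(methoxymethylidene)propanedioate | COC=C(C(=O)OC)C(=O)OC | starting material
16 | keto alkylidenemalonate: dimethyl 2-(3-oxopropylidene)malonate carrying the C4 quaternary carbon of 14 on the ketone | COC(=O)C(=CCC(=O)[C@](C)(C(=O)OC)[C@H](O[Si](C)(C)C(C)(C)C)CC/C(C)=C/CO[Si](C)(C)C(C)(C)C)C(=O)OC | intermediate
17 | pyrone triene, methyl 6-[(2R,3R,6E)-3,8-bis(tert-butyldimethylsilyloxy)-1-methoxy-2,6-dimethyl-1-oxooct-6-en-2-yl]-2-oxo-2H-pyran-3-carboxylate | COC(=O)C1=CC=C(OC1=O)[C@](C)(C(=O)OC)[C@H](O[Si](C)(C)C(C)(C)C)CC/C(C)=C/CO[Si](C)(C)C(C)(C)C | intermediate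
18 | bridged lactone cycloadduct: bicyclo[2.2.2]octene with O–C(=O) bridging C5 and C8, drawn with C1 syn to the lactone bridge (the isomer with C1 syn to the C6=C7 bridge gives the same diene) | C[C@]1(C(=O)OC)[C@]23C=C[C@](C(=O)OC)(C(=O)O2)[C@@H](CO[Si](C)(C)C(C)(C)C)[C@]3(C)CC[C@H]1O[Si](C)(C)C(C)(C)C | intermediate
19 | bicyclic dienoate: C5=C6–C7=C8 diene, C17 and C19 methyl esters, C20 syn to C19 and to C11, C3 silyloxy cis to C19 | C[C@]1(C(=O)OC)C2=CC=C(C(=O)OC)[C@@H](CO[Si](C)(C)C(C)(C)C)[C@]2(C)CC[C@H]1O[Si](C)(C)C(C)(C)C | intermediate
20 | saturated trans-decalin diester, H5 anti to C20, C8 ester axial (syn to C20) | C[C@]1(C(=O)OC)[C@H]2CC[C@@H](C(=O)OC)[C@@H](CO[Si](C)(C)C(C)(C)C)[C@]2(C)CC[C@H]1O[Si](C)(C)C(C)(C)C | intermediate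
21 | saturated trans-decalin diester, C8 ester equatorial (trans to C11) | C[C@]1(C(=O)OC)[C@H]2CC[C@H](C(=O)OC)[C@@H](CO[Si](C)(C)C(C)(C)C)[C@]2(C)CC[C@H]1O[Si](C)(C)C(C)(C)C | intermediate
22 | C17,C19-diol with C3 and C11 tert-butyldimethylsilyl ethers | C[C@]1(CO)[C@H]2CC[C@H](CO)[C@@H](CO[Si](C)(C)C(C)(C)C)[C@]2(C)CC[C@H]1O[Si](C)(C)C(C)(C)C | intermediate
23 | C17,C19-bis(tert-butyldiphenylsilyl) ether with C3 and C11 tert-butyldimethylsilyl ethers | C[C@]1(CO[Si](c3ccccc3)(c3ccccc3)C(C)(C)C)[C@H]2CC[C@H](CO[Si](c3ccccc3)(c3ccccc3)C(C)(C)C)[C@@H](CO[Si](C)(C)C(C)(C)C)[C@]2(C)CC[C@H]1O[Si](C)(C)C(C)(C)C | intermediate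
24 | C11 primary alcohol of 23 | C[C@]1(CO[Si](c3ccccc3)(c3ccccc3)C(C)(C)C)[C@H]2CC[C@H](CO[Si](c3ccccc3)(c3ccccc3)C(C)(C)C)[C@@H](CO)[C@]2(C)CC[C@H]1O[Si](C)(C)C(C)(C)C | intermediate
25 | C11 aldehyde | C[C@]1(CO[Si](c3ccccc3)(c3ccccc3)C(C)(C)C)[C@H]2CC[C@H](CO[Si](c3ccccc3)(c3ccccc3)C(C)(C)C)[C@@H](C=O)[C@]2(C)CC[C@H]1O[Si](C)(C)C(C)(C)C | intermediate
26 | C9-vinyl compound (C11=C12) | C[C@]1(CO[Si](c3ccccc3)(c3ccccc3)C(C)(C)C)[C@H]2CC[C@H](CO[Si](c3ccccc3)(c3ccccc3)C(C)(C)C)[C@@H](C=C)[C@]2(C)CC[C@H]1O[Si](C)(C)C(C)(C)C | intermediate
27 | 3-bromofuran-2(5H)-one | O=C1OCC=C1Br | starting material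
28 | B-alkyl-9-BBN borane (boron on C12) | C[C@]1(CO[Si](c3ccccc3)(c3ccccc3)C(C)(C)C)[C@H]2CC[C@H](CO[Si](c3ccccc3)(c3ccccc3)C(C)(C)C)[C@@H](CCB3C4CCCC3CCC4)[C@]2(C)CC[C@H]1O[Si](C)(C)C(C)(C)C | intermediate
29 | silyl-protected target | C[C@]1(CO[Si](c3ccccc3)(c3ccccc3)C(C)(C)C)[C@H]2CC[C@H](CO[Si](c3ccccc3)(c3ccccc3)C(C)(C)C)[C@@H](CCC3=CCOC3=O)[C@]2(C)CC[C@H]1O[Si](C)(C)C(C)(C)C | intermediate
30 | 14-deoxy-17-hydroxyandrographolide | C[C@]1(CO)[C@H]2CC[C@H](CO)[C@@H](CCC3=CCOC3=O)[C@]2(C)CC[C@H]1O | target

## Step count and least certain steps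

Total step count: 20. Longest linear sequence: 19 steps (steps 1–3 and 5–20 from geraniol 1); step 4 is a one-step side branch from 5 and 6.

**Step 11 (key step).** The most likely failure is insufficient discrimination between the two chair-like tether arrangements at the temperature the cascade needs, because the energy gap rests on two modest conformational preferences. Material would then be diverted into the series epimeric at C9 and C10, which cannot be corrected later. A second concern is slow cycloaddition, since the tether forces the electrophilic pyrone terminus onto the more substituted alkene carbon; longer heating then invites 1,5-hydrogen shifts in the diene. The fallback strengthens the controlling element instead of the conditions, by enlarging the silyl group on the C3 oxygen, whose axial orientation is penalised by contact with the pyrone ring. It sets out from alcohol 12: iPr3SiOTf and 2,6-lutidine give the triisopropylsilyl ether F1, which is oxidised as in step 9 to ketone F2, annulated with 15 as in step 10 to pyrone F3, and heated as in step 11 to dienoate F4. F4 then follows the operations of steps 12 to 19: hydrogenation to F5, equilibration to F6, hydride reduction to diol F7, diphenylsilylation to F8, selective desilylation to alcohol F9, oxidation to aldehyde F10, methylenation to F11, and hydroboration and coupling with 27 to F12. The fluoride treatment of step 20 removes every silyl group and brings the detour back to the route at 30.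

**Step 7.** The dianion 11 is a conjugated dienolate. Methylation at the terminal carbon or on oxygen, or plain proton return to the conjugated ethylidene ester, may compete with α-methylation, and the facial bias may be weaker than with a saturated α-substituent. The fallback builds the quaternary centre on a non-conjugated enolate and makes the vinyl group afterwards. It sets out from aldehyde 4 and auxiliary 5. Acylation of 5 with pent-4-enoyl chloride gives imide F13. Its boron enolate aldol with 4 under the conditions of step 5 gives the α-allyl adduct F14, and methanolysis as in step 6 gives ester F15. Dianion methylation (the classical case with an α-alkyl group) gives F16, with the allyl group where the vinyl group of 12 sits. RuHCl(CO)(PPh3)3 moves the alkene to the (E)-prop-1-enyl compound F17, and ethenolysis with ethene and the second-generation Grubbs catalyst RuCl2(=CHPh)(H2IMes)(PCy3) trims it to the vinyl group, which comes back to the route at 12.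

**Step 9.** Attack of the oxygen nucleophile at the terminal carbon (aldehyde formation) or slow turnover may occur, because the alkene sits on a quaternary carbon and is flanked by an ester and a silyloxy group that can coordinate palladium. The fallback uses a different Markovnikov hydration and sets out from 13. Hg(OAc)2 in THF/H2O adds to the monosubstituted alkene, which is favoured by the steep fall of oxymercuration rates with alkene substitution and by the deactivating allylic oxygen on the trisubstituted alkene, to give organomercurial F18. NaBH4 reduces F18 to the secondary alcohol F19 (both carbinol epimers), and Dess–Martin oxidation comes back to the route at 14.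

**Step 12.** Alkene migration on the catalyst surface into the tetrasubstituted, ester-conjugated C8=C9 position would erase C9, and the C5=C6 bond between two quaternary carbons may be reduced slowly or with imperfect facial selectivity. The fallback replaces surface hydrogenation of the diene by electron transfer and sets out from 19. Mg in MeOH effects 1,6-reduction, with protonation at C5 anti to C20 and no metal hydride that could walk the alkene, giving the C6=C7 ester F20. The remaining disubstituted alkene is hydrogenated over Pd/C without creating a stereocentre, and the C8 mixture is equilibrated under the conditions of step 13, which comes back to the route at 21.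

**Step 19.** Base-induced opening or isomerisation of bromolactone 27 and protodeboronation of the hindered borane may outrun transmetalation. The fallback makes the C12–C13 bond by enolate alkylation and sets out from 26. Hydroboration with 9-BBN and oxidative work-up (NaOH, H2O2) give the primary alcohol F21, and I2, PPh3 and imidazole give iodide F22. Alkylation of the lithium enolate of 3-(phenylsulfanyl)oxolan-2-one with F22 gives lactone F23. Oxidation with mCPBA at −78 °C gives sulfoxide F24, and its thermal syn-elimination in toluene at 110 °C forms the endocyclic butenolide, which comes back to the route at 29.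

## Further compounds

F1 | step 11 | triisopropylsilyl analogue of 13 (C3 ether) | C=C[C@](C)(C(=O)OC)[C@H](O[Si](C(C)C)(C(C)C)C(C)C)CC/C(C)=C/CO[Si](C)(C)C(C)(C)C
F2 | step 11 | triisopropylsilyl analogue of ketone 14 | CC(=O)[C@](C)(C(=O)OC)[C@H](O[Si](C(C)C)(C(C)C)C(C)C)CC/C(C)=C/CO[Si](C)(C)C(C)(C)C
F3 | step 11 | triisopropylsilyl analogue of pyrone 17 | COC(=O)C1=CC=C(OC1=O)[C@](C)(C(=O)OC)[C@H](O[Si](C(C)C)(C(C)C)C(C)C)CC/C(C)=C/CO[Si](C)(C)C(C)(C)C
F4 | step 11 | triisopropylsilyl analogue of dienoate 19 | C[C@]1(C(=O)OC)C2=CC=C(C(=O)OC)[C@@H](CO[Si](C)(C)C(C)(C)C)[C@]2(C)CC[C@H]1O[Si](C(C)C)(C(C)C)C(C)C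
F5 | step 11 | triisopropylsilyl analogue of 20 (C8 ester axial) | C[C@]1(C(=O)OC)[C@H]2CC[C@@H](C(=O)OC)[C@@H](CO[Si](C)(C)C(C)(C)C)[C@]2(C)CC[C@H]1O[Si](C(C)C)(C(C)C)C(C)C
F6 | step 11 | triisopropylsilyl analogue of 21 (C8 ester equatorial) | C[C@]1(C(=O)OC)[C@H]2CC[C@H](C(=O)OC)[C@@H](CO[Si](C)(C)C(C)(C)C)[C@]2(C)CC[C@H]1O[Si](C(C)C)(C(C)C)C(C)C
F7 | step 11 | triisopropylsilyl analogue of diol 22 | C[C@]1(CO)[C@H]2CC[C@H](CO)[C@@H](CO[Si](C)(C)C(C)(C)C)[C@]2(C)CC[C@H]1O[Si](C(C)C)(C(C)C)C(C)C
F8 | step 11 | triisopropylsilyl analogue of 23 | C[C@]1(CO[Si](c3ccccc3)(c3ccccc3)C(C)(C)C)[C@H]2CC[C@H](CO[Si](c3ccccc3)(c3ccccc3)C(C)(C)C)[C@@H](CO[Si](C)(C)C(C)(C)C)[C@]2(C)CC[C@H]1O[Si](C(C)C)(C(C)C)C(C)C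
F9 | step 11 | triisopropylsilyl analogue of alcohol 24 | C[C@]1(CO[Si](c3ccccc3)(c3ccccc3)C(C)(C)C)[C@H]2CC[C@H](CO[Si](c3ccccc3)(c3ccccc3)C(C)(C)C)[C@@H](CO)[C@]2(C)CC[C@H]1O[Si](C(C)C)(C(C)C)C(C)C
F10 | step 11 | triisopropylsilyl analogue of aldehyde 25 | C[C@]1(CO[Si](c3ccccc3)(c3ccccc3)C(C)(C)C)[C@H]2CC[C@H](CO[Si](c3ccccc3)(c3ccccc3)C(C)(C)C)[C@@H](C=O)[C@]2(C)CC[C@H]1O[Si](C(C)C)(C(C)C)C(C)C
F11 | step 11 | triisopropylsilyl analogue of vinyl compound 26 | C[C@]1(CO[Si](c3ccccc3)(c3ccccc3)C(C)(C)C)[C@H]2CC[C@H](CO[Si](c3ccccc3)(c3ccccc3)C(C)(C)C)[C@@H](C=C)[C@]2(C)CC[C@H]1O[Si](C(C)C)(C(C)C)C(C)C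
F12 | step 11 | triisopropylsilyl analogue of 29 | C[C@]1(CO[Si](c3ccccc3)(c3ccccc3)C(C)(C)C)[C@H]2CC[C@H](CO[Si](c3ccccc3)(c3ccccc3)C(C)(C)C)[C@@H](CCC3=CCOC3=O)[C@]2(C)CC[C@H]1O[Si](C(C)C)(C(C)C)C(C)C
F13 | step 7 | (4S)-4-benzyl-3-(pent-4-enoyl)oxazolidin-2-one | C=CCCC(=O)N1[C@@H](Cc2ccccc2)COC1=O
F14 | step 7 | α-allyl syn-aldol imide (allyl analogue of 9) | O=C1OC[C@H](Cc2ccccc2)N1C(=O)[C@@H](CC=C)[C@H](O)CC/C(C)=C/CO[Si](C)(C)C(C)(C)C
F15 | step 7 | α-allyl hydroxy methyl ester (allyl analogue of 10) | C=CC[C@H](C(=O)OC)[C@H](O)CC/C(C)=C/CO[Si](C)(C)C(C)(C)C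
F16 | step 7 | α-allyl α-methyl hydroxy ester (allyl analogue of 12) | C=CC[C@](C)(C(=O)OC)[C@H](O)CC/C(C)=C/CO[Si](C)(C)C(C)(C)C
F17 | step 7 | α-[(E)-prop-1-enyl] α-methyl hydroxy ester | C/C=C/[C@](C)(C(=O)OC)[C@H](O)CC/C(C)=C/CO[Si](C)(C)C(C)(C)C
F18 | step 9 | β-hydroxyalkylmercury acetate from 13 (carbinol epimers) | CC(=O)O[Hg]CC(O)[C@](C)(C(=O)OC)[C@H](O[Si](C)(C)C(C)(C)C)CC/C(C)=C/CO[Si](C)(C)C(C)(C)C
F19 | step 9 | secondary alcohol, 1-hydroxyethyl analogue of 14 (carbinol epimers) | CC(O)[C@](C)(C(=O)OC)[C@H](O[Si](C)(C)C(C)(C)C)CC/C(C)=C/CO[Si](C)(C)C(C)(C)C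
F20 | step 12 | C6=C7 alkene diester with H5 anti to C20 (C8 drawn equatorial; formed as a C8 mixture) | C[C@]1(C(=O)OC)[C@H]2C=C[C@H](C(=O)OC)[C@@H](CO[Si](C)(C)C(C)(C)C)[C@]2(C)CC[C@H]1O[Si](C)(C)C(C)(C)C
F21 | step 19 | C12 primary alcohol | C[C@]1(CO[Si](c3ccccc3)(c3ccccc3)C(C)(C)C)[C@H]2CC[C@H](CO[Si](c3ccccc3)(c3ccccc3)C(C)(C)C)[C@@H](CCO)[C@]2(C)CC[C@H]1O[Si](C)(C)C(C)(C)C
F22 | step 19 | C12 primary iodide | C[C@]1(CO[Si](c3ccccc3)(c3ccccc3)C(C)(C)C)[C@H]2CC[C@H](CO[Si](c3ccccc3)(c3ccccc3)C(C)(C)C)[C@@H](CCI)[C@]2(C)CC[C@H]1O[Si](C)(C)C(C)(C)C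
F23 | step 19 | α-alkyl-α-(phenylsulfanyl)butyrolactone (epimers at the lactone α-carbon) | C[C@]1(CO[Si](c3ccccc3)(c3ccccc3)C(C)(C)C)[C@H]2CC[C@H](CO[Si](c3ccccc3)(c3ccccc3)C(C)(C)C)[C@@H](CCC3(Sc4ccccc4)CCOC3=O)[C@]2(C)CC[C@H]1O[Si](C)(C)C(C)(C)C
F24 | step 19 | α-alkyl-α-(phenylsulfinyl)butyrolactone (sulfoxide of F23) | C[C@]1(CO[Si](c3ccccc3)(c3ccccc3)C(C)(C)C)[C@H]2CC[C@H](CO[Si](c3ccccc3)(c3ccccc3)C(C)(C)C)[C@@H](CCC3(S(=O)c4ccccc4)CCOC3=O)[C@]2(C)CC[C@H]1O[Si](C)(C)C(C)(C)C
A1 | alternative 1 | (S)-4-(tert-butyldimethylsilyloxymethyl)-2-methylcyclohex-2-enone, ring B enone | O=C1CC[C@H](CO[Si](C)(C)C(C)(C)C)C=C1C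
A2 | alternative 1 | vinylmagnesium bromide | C=C[Mg]Br
A3 | alternative 1 | (E)-1,3-dichlorobut-2-ene | ClC/C=C(\C)Cl
A4 | alternative 1 | 2-(3-chlorobut-2-enyl)-2-methyl-3-vinyl-4-(silyloxymethyl)cyclohexanone with C8, C9, C10 set | O=C1CC[C@H](CO[Si](C)(C)C(C)(C)C)[C@@H](C=C)[C@]1(C)C/C=C(\C)Cl
A5 | alternative 2 | methyl 5-(1-methyl-2,6-dioxocyclohexyl)-3-oxopentanoate, prochiral triketone | COC(=O)CC(=O)CCC1(C)C(=O)CCCC1=O
A6 | alternative 2 | bicyclic enedione ester with quaternary C10 set | COC(=O)C1=C2CCCC(=O)[C@]2(C)CCC1=O
A7 | alternative 3 | seven-membered-ring C4–C19 epoxide with the C3 silyloxy group on the carbon next to C19 | C[C@@]12O[C@@H]1[C@H](O[Si](C)(C)C(C)(C)C)CC[C@]3(C)[C@@H]2CC[C@H](CO[Si](C)(C)C(C)(C)C)[C@H]3CCOCc1ccccc1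
A8 | alternative 3 | methylaluminium bis(4-bromo-2,6-di-tert-butylphenoxide) | C[Al](Oc1c(cc(Br)cc1C(C)(C)C)C(C)(C)C)Oc1c(cc(Br)cc1C(C)(C)C)C(C)(C)C
A9 | alternative 3 | trans-decalin with C3 silyl ether and quaternary C4 bearing methyl and the C19 aldehyde | C[C@]1(C=O)[C@H]2CC[C@H](CO[Si](C)(C)C(C)(C)C)[C@@H](CCOCc3ccccc3)[C@]2(C)CC[C@H]1O[Si](C)(C)C(C)(C)C
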